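The runs were computed from invented constants, noise included.

**Two plateaus.** In the earlier runs the plateau isomer share, meaning isomer of the product over isomer plus target, moves less than the charged share of other conformer does: delta reads 8.24% and theta 7.82%, while their charges hold 9.09% and 6.28%.

| setting | delta | theta | flask |
|---|---|---|---|
| substrate | 0.40 M | 0.40 M | 0.40 M |
| other conformer | 0.10 equiv | 0.067 equiv | 0.100 equiv |
| gas | 55 mM (held) | 55 mM (held) | 55 mM (held) |
| remark | the very flask that is asked about, followed so far | run made earlier |  |
| time |  |  | 2.0 h |

| run | time / min | isomer of the product / % | target / % |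
|---|---|---|---|
| delta | 1.50 | 5.4 | 47.7 |
| delta | 5.00 | 8.3 | 92.1 |
| delta | 8.00 | 7.3 | 91.9 |
| delta | 12.0 | 8.0 | 92.6 |
| delta | 20.0 | 8.6 | 92.0 |
| delta | 25.0 | 9.2 | 92.2 |
| theta | 3.00 | 7.9 | 82.8 |
| theta | 10.0 | 7.9 | 92.4 |
| theta | 15.0 | 7.7 | 91.6 |
| theta | 25.0 | 8.3 | 92.7 |
| theta | 40.0 | 7.4 | 91.7 |
| theta | 50.0 | 7.8 | 92.2 |

(scatter of a reading: 0.5 percentage points)

* share of isomer of the product in isomer of the product plus target at 5.0 s
* share of isomer of the product in isomer of the product plus target at 2.0 h

- the earlier runs were read with a standard deviation of 0.5 percentage points
- at the start none of the gas is in solution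

**Two extremes.** Picture first frozen conformers, where the plateau equals the charged share, and then conformers equilibrated at once (the Curtin–Hammett picture), where the plateau ignores the charge. The readings put you close to the second, with 0.149 as the charge memory, the shift in plateau share per shift in charged share, a reading carrying the scatter of 0.5 percentage points per point. In the asked flask this splits the plateau into a head start of 1.35% of the charge and a base share of 6.89%.

**Early share.** If the pace up to 1.50 min was steady, isomer plus target at 5.0 s is 2.95%. With the head start delivered whole, a first answer gives 1.56% of isomer; putting that back leaves less target, so isomer is 1.45%, a share of 49.2%. With no head start yet, the base share runs by itself, so the share is 6.89%. My reckoning takes the mean of these two, 28.0%, and 8.24% at 2.0 h.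

**The forecast.** It says 20% and 8.4%, calling the early share “clearly elevated, though the size is poorly constrained”, so it sits below my mean at 5.0 s.

**The flask.** The flask gives 35.8% at 5.0 s and 8.15% at 2.0 h.

    partner + other conformer → isomer of the product (k = 8.67 L mol⁻¹ s⁻¹)
    gas ⇌ partner, rate k2*(csat - [partner]) (kL = 0.0614 s⁻¹)
    substrate + partner → target (k = 0.760 L mol⁻¹ s⁻¹)
    substrate ⇌ other conformer (K = 0.0100, k = 0.00251 s⁻¹)
    partner ⇌ dormant form (K = 110, k = 0.00394 s⁻¹)

**The neighbour.** The early share of the flask lies above my mean and below the whole-head-start bound. Take the neighbour, the same flask with 0.250 equiv of other conformer, a charged share of 20.0%. Base share plus memory times that charge gives 9.87%, whereas the neighbour stands at 9.14% at 2.0 h, lower, and the memory between the neighbour and the flask comes to 0.0907.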